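**Retrosynthetic overview** (prostanoid numbering: C1 = ester carbon, ring = C8–C12, C9 = ketone, C12 = carbinol)
1. 26 ⇐ 25 (O-silyl) ⇐ acyclic enyne-enal 24 by cutting the ring bond C8–C9 (ketone carbon to the ring carbon that carries the alkylidene). One rhodium-catalysed 5-exo alkyne hydroacylation makes the only ring, the cross-conjugated chlorodienone and the 7E trisubstituted olefin.
2. Enabling feature: in the ring C8–C9–C10–C11–C12 the C9 carbonyl sits directly on the exocyclic C7=C8 double bond, the pattern left by syn addition of an aldehyde C–H across a C7≡C8 alkyne. The endocyclic cis C10(Cl)=C11 olefin and the fully substituted C12 hold aldehyde and alkyne 1,5 to each other.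
3. 24 ⇐ Sonogashira union (C6–C7) of alkyne 19 with vinyl iodide 22; the cis chloro-enal arm ⇐ Still–Gennari-type chloro-olefination (C10=C11) of aldehyde 14.
4. 14 ⇐ diol 9, whose two CH2O arms become the alkyne (C8, Ohira–Bestmann) and the enal (C11); C12 ⇐ Katsuki–Sharpless epoxidation of 2; the (Z)-octenyl chain ⇐ opening of epoxide 3 by a (Z)-heptenyl cuprate (C13–C14).
5. Ring order: a single carbocycle, closed in step 15; step 16 only frees the C12 hydroxyl.

Key step: step 15

Remark on the chemistry: phosphonate 17 is treated as non-commercial and is made in step 9. The facial sense of step 2 is taken from the usual tartrate face-selection rule (L-(+)-tartrate should give S here).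

**Step 1**
Reactants: 1 2-methylidenepropane-1,3-diol
Product: 2 2-{[(4-methoxybenzyl)oxy]methyl}prop-2-en-1-ol
Conditions: 1 (3 equiv), NaH (1 equiv), THF, 0 °C; 4-methoxybenzyl chloride (1 equiv), Bu4NI (cat.), 0 → 25 °C
Reagents that add atoms: 4-methoxybenzyl chloride, COc1ccc(CCl)cc1
Why: Williamson etherification of the mono-alkoxide of a symmetric diol used in excess should give the mono-ether and leave one allylic hydroxyl to direct the epoxidation.

**Step 2**
Reactants: 2 2-{[(4-methoxybenzyl)oxy]methyl}prop-2-en-1-ol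
Product: 3 (S)-(2-{[(4-methoxybenzyl)oxy]methyl}oxiran-2-yl)methanol
Conditions: Ti(OiPr)4 (10 mol %), L-(+)-diethyl tartrate (12 mol %), t-BuOOH (2 equiv), 4 Å molecular sieves, CH2Cl2, −20 °C
Reagents that add atoms: tert-butyl hydroperoxide, CC(C)(C)OO
Why: Katsuki–Sharpless asymmetric epoxidation, in which the allylic hydroxyl binds the titanium tartrate and L-(+)-tartrate should deliver oxygen to the face that makes the new quaternary centre (the future C12) S.

**Step 3**
Reactants: 3 (S)-(2-{[(4-methoxybenzyl)oxy]methyl}oxiran-2-yl)methanol; 4 1-iodopentane; 5 acetylene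
Product: 9 (2R,4Z)-2-{[(4-methoxybenzyl)oxy]methyl}dec-4-ene-1,2-diol, via pentyllithium 6 (not isolated), via lithium dipentylcuprate 7 (not isolated), via lithium di[(Z)-hept-1-enyl]cuprate 8 (not isolated)
Conditions: 4, t-BuLi (2 equiv), Et2O–pentane, −78 → 25 °C; CuBr·SMe2 (0.5 equiv), −40 °C; 5 (1 equiv per pentyl group), −50 → −25 °C; then 3 (0.4 equiv per cuprate), −25 → 0 °C; aq. NH4Cl/NH3
Reagents that add atoms: none
Why: Syn carbocupration of acetylene fixes the Z geometry of the heptenyl group, and organocuprate SN2 opening of the 2,2-disubstituted epoxide at its CH2 terminus leaves the C12 configuration untouched.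

**Step 4**
Reactants: 9 (2R,4Z)-2-{[(4-methoxybenzyl)oxy]methyl}dec-4-ene-1,2-diol
Product: 10 triethyl({(2S,4Z)-2-{[(4-methoxybenzyl)oxy]methyl}-2-[(triethylsilyl)oxy]dec-4-en-1-yl}oxy)silane
Conditions: triethylsilyl trifluoromethanesulfonate (2.5 equiv), 2,6-lutidine (4 equiv), CH2Cl2, −78 → 0 °C
Reagents that add atoms: triethylsilyl trifluoromethanesulfonate, CC[Si](CC)(CC)OS(=O)(=O)C(F)(F)F
Why: The silyl triflate is reactive enough to silylate both the primary and the hindered tertiary hydroxyl (the descriptor changes only through CIP priorities).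

**Step 5**
Reactants: 10 triethyl({(2S,4Z)-2-{[(4-methoxybenzyl)oxy]methyl}-2-[(triethylsilyl)oxy]dec-4-en-1-yl}oxy)silane
Product: 11 (2S,4Z)-2-{[(4-methoxybenzyl)oxy]methyl}-2-[(triethylsilyl)oxy]dec-4-enal
Conditions: (COCl)2 (4 equiv), DMSO (8 equiv), CH2Cl2, −78 → −40 °C; Et3N, → 0 °C
Reagents that add atoms: none
Why: Swern oxidation of a primary triethylsilyl ether, in which the chlorosulfonium salt cleaves only the unhindered primary O–Si bond and oxidises that oxygen in place, should leave the tertiary silyl ether, the PMB ether and the Z olefin intact.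

**Step 6**
Reactants: 11 (2S,4Z)-2-{[(4-methoxybenzyl)oxy]methyl}-2-[(triethylsilyl)oxy]dec-4-enal
Product: 12 (3R,5Z)-3-{[(4-methoxybenzyl)oxy]methyl}-3-[(triethylsilyl)oxy]undec-5-en-1-yne
Conditions: dimethyl (1-diazo-2-oxopropyl)phosphonate (1.5 equiv), K2CO3 (2 equiv), MeOH, 0 → 25 °C
Reagents that add atoms: dimethyl (1-diazo-2-oxopropyl)phosphonate, CC(=O)C(=[N+]=[N-])P(=O)(OC)OC
Why: Ohira–Bestmann (Seyferth–Gilbert) homologation turns the aldehyde into the terminal alkyne, and the aldehyde has no α-hydrogen, so the quaternary centre cannot epimerise.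

**Step 7**
Reactants: 12 (3R,5Z)-3-{[(4-methoxybenzyl)oxy]methyl}-3-[(triethylsilyl)oxy]undec-5-en-1-yne
Product: 13 (2R,4Z)-2-ethynyl-2-[(triethylsilyl)oxy]dec-4-en-1-ol
Conditions: DDQ (1.3 equiv), CH2Cl2/pH 7 buffer (10:1), 0 °C
Reagents that add atoms: none
Why: Oxidative cleavage of the electron-rich PMB ether by DDQ under buffered conditions should spare the tertiary silyl ether, the alkyne and the isolated Z olefin.

**Step 8**
Reactants: 13 (2R,4Z)-2-ethynyl-2-[(triethylsilyl)oxy]dec-4-en-1-ol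
Product: 14 (2R,4Z)-2-ethynyl-2-[(triethylsilyl)oxy]dec-4-enal
Conditions: Dess–Martin periodinane (1.5 equiv), NaHCO3, CH2Cl2, 0 → 25 °C
Reagents that add atoms: none
Why: Dess–Martin oxidation of the neopentyl-type primary alcohol is mild and non-acidic, and the product aldehyde is non-enolisable.

**Step 9**
Reactants: 15 methyl 2-[bis(2,2,2-trifluoroethoxy)phosphoryl]acetate
Product: 17 methyl 2-[bis(2,2,2-trifluoroethoxy)phosphoryl]-2-chloroacetate, via methyl 2-[bis(2,2,2-trifluoroethoxy)phosphoryl]-2,2-dichloroacetate 16 (not isolated)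
Conditions: aq. NaOCl (excess), pH 7, 0 °C, crude organic layer used directly; Na2SO3 (1.1 equiv), H2O/EtOH, 0 °C
Reagents that add atoms: sodium hypochlorite, [Na+].[O-]Cl
Why: Exhaustive hypochlorite chlorination of the active methylene followed by sulfite monodechlorination (halogenation–reduction of a phosphonoacetate) avoids the mono/di mixtures of a direct monochlorination.

**Step 10**
Reactants: 14 (2R,4Z)-2-ethynyl-2-[(triethylsilyl)oxy]dec-4-enal; 17 methyl 2-[bis(2,2,2-trifluoroethoxy)phosphoryl]-2-chloroacetate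
Product: 18 methyl (2E,4S,6Z)-2-chloro-4-ethynyl-4-[(triethylsilyl)oxy]dodeca-2,6-dienoate
Conditions: 17 (1.5 equiv), KN(SiMe3)2 (1.4 equiv), 18-crown-6 (3 equiv), THF, −78 °C; then 14, −78 °C
Reagents that add atoms: none
Why: Still–Gennari-type Horner–Wadsworth–Emmons olefination, in which fast irreversible elimination from the kinetic adduct of the bis(trifluoroethyl) phosphonate should place the ester cis to the quaternary carbon (the 2E chloro-enoate), the geometry required for the later ring closure.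

**Step 11**
Reactants: 18 methyl (2E,4S,6Z)-2-chloro-4-ethynyl-4-[(triethylsilyl)oxy]dodeca-2,6-dienoate
Product: 19 (2E,4S,6Z)-2-chloro-4-ethynyl-4-[(triethylsilyl)oxy]dodeca-2,6-dien-1-ol
Conditions: i-Bu2AlH (2.5 equiv), CH2Cl2, −78 °C; aq. potassium sodium tartrate (KNaC4H4O6)
Reagents that add atoms: none
Why: 1,2-Reduction of the enoate by the aluminium hydride at low temperature should not touch the vinyl chloride, the terminal alkyne or the olefin geometry.

**Step 12**
Reactants: 20 methyl hex-5-ynoate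
Product: 22 methyl (5E)-6-iodohex-5-enoate, via chloro[(1E)-6-methoxy-6-oxohex-1-enyl]zirconocene 21 (not isolated)
Conditions: Cp2Zr(H)Cl (1.2 equiv), THF, 25 °C; then I2, 0 °C
Reagents that add atoms: iodine, II
Why: Hydrozirconation adds Zr–H syn with zirconium on the terminal carbon, and iodinolysis with retention should give the (E)-vinyl iodide while the ester survives the short exposure.

**Step 13**
Reactants: 19 (2E,4S,6Z)-2-chloro-4-ethynyl-4-[(triethylsilyl)oxy]dodeca-2,6-dien-1-ol; 22 methyl (5E)-6-iodohex-5-enoate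
Product: 23 methyl (5E,9S,11Z)-9-[(1E)-2-chloro-3-hydroxyprop-1-enyl]-9-[(triethylsilyl)oxy]heptadeca-5,11-dien-7-ynoate
Conditions: Pd(PPh3)4 (5 mol %), CuI (10 mol %), Et3N (3 equiv), THF, 25 °C
Reagents that add atoms: none
Why: Sonogashira coupling joins the terminal alkyne to the vinyl iodide with retention of the E geometry, while the vinyl chloride is inert to zerovalent palladium at room temperature.

**Step 14**
Reactants: 23 methyl (5E,9S,11Z)-9-[(1E)-2-chloro-3-hydroxyprop-1-enyl]-9-[(triethylsilyl)oxy]heptadeca-5,11-dien-7-ynoate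
Product: 24 methyl (5E,9S,11Z)-9-[(1E)-2-chloro-3-oxoprop-1-enyl]-9-[(triethylsilyl)oxy]heptadeca-5,11-dien-7-ynoate
Conditions: Dess–Martin periodinane (1.5 equiv), NaHCO3, CH2Cl2, 0 °C
Reagents that add atoms: none
Why: Buffered Dess–Martin oxidation of the allylic alcohol should give the enal without isomerising the olefin that keeps CHO cis to the quaternary carbon.

**Step 15**
Reactants: 24 methyl (5E,9S,11Z)-9-[(1E)-2-chloro-3-oxoprop-1-enyl]-9-[(triethylsilyl)oxy]heptadeca-5,11-dien-7-ynoate
Product: 25 methyl (5E,7E)-7-{(5S)-3-chloro-5-[(2Z)-oct-2-enyl]-2-oxo-5-[(triethylsilyl)oxy]cyclopent-3-enylidene}hept-5-enoate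
Conditions: [Rh(cod)2]BF4 (10 mol %), (R)-BINAP (10 mol %), H2 (1 atm) in CH2Cl2 to form [Rh((R)-BINAP)]BF4, then Ar; 24, CH2Cl2 (0.05 M), 25 °C
Reagents that add atoms: none
Why: Oxidative addition of the aldehyde C–H bond of 24 to the cationic monovalent rhodium centre gives an acylrhodium hydride, the tethered C7≡C8 alkyne inserts syn into Rh–H (H to C7, Rh to C8) to give a six-membered acyl(alkenyl)rhodacycle, and C–C reductive elimination forms the C8–C9 bond and returns the catalyst. The closest known reaction type is the rhodium/diphosphine-catalysed intramolecular hydroacylation of 5-alkynals to 2-alkylidenecyclopentanones. The only ring, the cyclopentenone C8–C12, closes in the 5-exo-dig mode. No stereocentre is created: C12 is a spectator, the ligand chirality can affect only the rate, and the 7E geometry follows from the syn addition of acyl and H, which places the C6 dienyl chain anti to the C9 carbonyl. The step needs exo rather than endo closure and hydroacylation rather than decarbonylation; the cis C10(Cl)=C11 olefin and the fully substituted C12 hold CHO and alkyne close so that insertion should outrun CO loss, and endo closure would demand an anti hydrometalation.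

**Step 16**
Reactants: 25 methyl (5E,7E)-7-{(5S)-3-chloro-5-[(2Z)-oct-2-enyl]-2-oxo-5-[(triethylsilyl)oxy]cyclopent-3-enylidene}hept-5-enoate
Product: 26 methyl (5E,7E)-7-{(5S)-3-chloro-5-hydroxy-5-[(2Z)-oct-2-enyl]-2-oxocyclopent-3-enylidene}hept-5-enoate
Conditions: HF·pyridine, pyridine, THF, 0 °C
Reagents that add atoms: none
Why: Buffered fluoride cleavage of the tertiary triethylsilyl ether is non-basic and only weakly acidic, so the cross-conjugated dienone, the tertiary allylic alcohol and the methyl ester should survive.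

**Compound list**
1 | 2-methylidenepropane-1,3-diol | C=C(CO)CO | starting material
2 | 2-{[(4-methoxybenzyl)oxy]methyl}prop-2-en-1-ol | C=C(CO)COCc1ccc(OC)cc1 | intermediate
3 | (S)-(2-{[(4-methoxybenzyl)oxy]methyl}oxiran-2-yl)methanol | C1O[C@]1(CO)COCc2ccc(OC)cc2 | intermediate
4 | 1-iodopentane | CCCCCI | starting material
5 | acetylene | C#C | starting material
6 | pentyllithium | [Li]CCCCC | intermediate
7 | lithium dipentylcuprate | [Li+].CCCCC[Cu-]CCCCC | intermediate
8 | lithium di[(Z)-hept-1-enyl]cuprate | [Li+].CCCCC/C=C\[Cu-]/C=C\CCCCC | intermediate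
9 | (2R,4Z)-2-{[(4-methoxybenzyl)oxy]methyl}dec-4-ene-1,2-diol | CCCCC/C=C\C[C@](CO)(O)COCc1ccc(OC)cc1 | intermediate
10 | triethyl({(2S,4Z)-2-{[(4-methoxybenzyl)oxy]methyl}-2-[(triethylsilyl)oxy]dec-4-en-1-yl}oxy)silane | CCCCC/C=C\C[C@](CO[Si](CC)(CC)CC)(O[Si](CC)(CC)CC)COCc1ccc(OC)cc1 | intermediate
11 | (2S,4Z)-2-{[(4-methoxybenzyl)oxy]methyl}-2-[(triethylsilyl)oxy]dec-4-enal | CCCCC/C=C\C[C@](C=O)(O[Si](CC)(CC)CC)COCc1ccc(OC)cc1 | intermediate
12 | (3R,5Z)-3-{[(4-methoxybenzyl)oxy]methyl}-3-[(triethylsilyl)oxy]undec-5-en-1-yne | CCCCC/C=C\C[C@](C#C)(O[Si](CC)(CC)CC)COCc1ccc(OC)cc1 | intermediate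
13 | (2R,4Z)-2-ethynyl-2-[(triethylsilyl)oxy]dec-4-en-1-ol | CCCCC/C=C\C[C@](C#C)(O[Si](CC)(CC)CC)CO | intermediate
14 | (2R,4Z)-2-ethynyl-2-[(triethylsilyl)oxy]dec-4-enal | CCCCC/C=C\C[C@](C#C)(O[Si](CC)(CC)CC)C=O | intermediate
15 | methyl 2-[bis(2,2,2-trifluoroethoxy)phosphoryl]acetate | COC(=O)CP(=O)(OCC(F)(F)F)OCC(F)(F)F | starting material
16 | methyl 2-[bis(2,2,2-trifluoroethoxy)phosphoryl]-2,2-dichloroacetate | COC(=O)C(Cl)(Cl)P(=O)(OCC(F)(F)F)OCC(F)(F)F | intermediate
17 | methyl 2-[bis(2,2,2-trifluoroethoxy)phosphoryl]-2-chloroacetate (racemic) | COC(=O)C(Cl)P(=O)(OCC(F)(F)F)OCC(F)(F)F | intermediate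
18 | methyl (2E,4S,6Z)-2-chloro-4-ethynyl-4-[(triethylsilyl)oxy]dodeca-2,6-dienoate | CCCCC/C=C\C[C@](C#C)(O[Si](CC)(CC)CC)/C=C(Cl)\C(=O)OC | intermediate
19 | (2E,4S,6Z)-2-chloro-4-ethynyl-4-[(triethylsilyl)oxy]dodeca-2,6-dien-1-ol | CCCCC/C=C\C[C@](C#C)(O[Si](CC)(CC)CC)/C=C(Cl)\CO | intermediate
20 | methyl hex-5-ynoate | C#CCCCC(=O)OC | starting material
21 | chloro[(1E)-6-methoxy-6-oxohex-1-enyl]zirconocene | COC(=O)CCC/C=C/[Zr](Cl)(C1C=CC=C1)C1C=CC=C1 | intermediate
22 | methyl (5E)-6-iodohex-5-enoate | COC(=O)CCC/C=C/I | intermediate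
23 | methyl (5E,9S,11Z)-9-[(1E)-2-chloro-3-hydroxyprop-1-enyl]-9-[(triethylsilyl)oxy]heptadeca-5,11-dien-7-ynoate | CCCCC/C=C\C[C@](C#C/C=C/CCCC(=O)OC)(O[Si](CC)(CC)CC)/C=C(Cl)\CO | intermediate
24 | methyl (5E,9S,11Z)-9-[(1E)-2-chloro-3-oxoprop-1-enyl]-9-[(triethylsilyl)oxy]heptadeca-5,11-dien-7-ynoate | CCCCC/C=C\C[C@](C#C/C=C/CCCC(=O)OC)(O[Si](CC)(CC)CC)/C=C(Cl)\C=O | intermediate
25 | methyl (5E,7E)-7-{(5S)-3-chloro-5-[(2Z)-oct-2-enyl]-2-oxo-5-[(triethylsilyl)oxy]cyclopent-3-enylidene}hept-5-enoate | CCCCC/C=C\C[C@]1(O[Si](CC)(CC)CC)C=C(Cl)C(=O)/C1=C/C=C/CCCC(=O)OC | intermediate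
26 | methyl (5E,7E)-7-{(5S)-3-chloro-5-hydroxy-5-[(2Z)-oct-2-enyl]-2-oxocyclopent-3-enylidene}hept-5-enoate | CCCCC/C=C\C[C@]1(O)C=C(Cl)C(=O)/C1=C/C=C/CCCC(=O)OC | target

**Step count**
Total steps: 16. Longest linear sequence: 14 steps (1 → 26 through steps 1–8, 10, 11 and 13–16); steps 9 and 12 prepare side fragments.

**Three steps most likely to fail**

Step 15. The acylrhodium hydride may lose CO (decarbonylation) before the alkyne inserts, or insertion may stall because the alkyne sits next to the fully substituted C12. The fallback sets out from 24 and comes back at 26, forming the same C8–C9 bond by another mechanism. Nickel-catalysed reductive aldehyde–alkyne cyclisation (Ni(cod)2, PBu3, Et3SiH, THF, 25 °C) couples aldehyde and alkyne on zerovalent nickel to an oxanickelacycle, so no acyl–metal hydride exists and CO loss is excluded. The silane then delivers H to C7 syn, which should give methyl (5E,7Z)-7-{(5S)-3-chloro-5-[(2Z)-oct-2-enyl]-2,5-bis[(triethylsilyl)oxy]cyclopent-3-enylidene}hept-5-enoate F1 as C9 epimers; the chain is still anti to C9 and the descriptor changes only because C9 loses its carbonyl priority. HF·pyridine should then give methyl (5E,7Z)-7-{(5S)-3-chloro-2,5-dihydroxy-5-[(2Z)-oct-2-enyl]cyclopent-3-enylidene}hept-5-enoate F2. MnO2 in CH2Cl2 should oxidise only the doubly allylic secondary alcohol and give 26.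

Step 10. Geometric control may be poor at the hindered, α-quaternary aldehyde, giving mainly the isomer with the ester trans to C12, which cannot cyclise later. The fallback sets out from 14 and comes back at 19, and lets lactonisation set the geometry. Horner–Wadsworth–Emmons reaction of 14 with commercial triethyl 2-chloro-2-phosphonoacetate (NaH, THF) should give ethyl (4S,6Z)-2-chloro-4-ethynyl-4-[(triethylsilyl)oxy]dodeca-2,6-dienoate F3 as a mixture at C2=C3. HF·pyridine frees the tertiary alcohol to ethyl (4S,6Z)-2-chloro-4-ethynyl-4-hydroxydodeca-2,6-dienoate F4. Sensitised irradiation (350 nm, benzophenone, MeCN) interconverts the geometric isomers, and since only the cis isomer can lactonise, the mixture should drain into (5S)-3-chloro-5-ethynyl-5-[(2Z)-oct-2-enyl]furan-2(5H)-one F5. i-Bu2AlH (3 equiv, −78 → 0 °C) should reduce the lactone to (2E,4S,6Z)-2-chloro-4-ethynyldodeca-2,6-diene-1,4-diol F6. Triethylsilyl trifluoromethanesulfonate/2,6-lutidine gives (2E,4S,6Z)-2-chloro-4-ethynyl-1,4-bis[(triethylsilyl)oxy]dodeca-2,6-diene F7, and pyridinium p-toluenesulfonate in MeOH at 0 °C should remove only the primary allylic silyl group to give 19.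

Step 3. The alkenyl cuprate may attack the neopentyl-type epoxide carbon too slowly and decay thermally, or the epoxy alkoxide may undergo base-induced Payne-type equilibration, which would erode the enantiomeric purity. The fallback sets out from 3 and comes back at 9, trading the cuprate for an alkyne nucleophile and a separate reduction. The alkynylalane Et2Al–C≡C–C5H11 (from hept-1-yne, n-BuLi and Et2AlCl; toluene, 0 °C) is delivered from the aluminium alkoxide of 3 to the CH2 terminus and should give (2R)-2-{[(4-methoxybenzyl)oxy]methyl}dec-4-yne-1,2-diol F8. Semihydrogenation (H2, Pd/CaCO3/Pb(OAc)2, quinoline, EtOAc) should then give 9 with the Z olefin.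

**Further compounds**
F1 | step 15 | methyl (5E,7Z)-7-{(5S)-3-chloro-5-[(2Z)-oct-2-enyl]-2,5-bis[(triethylsilyl)oxy]cyclopent-3-enylidene}hept-5-enoate (C9 epimers) | CCCCC/C=C\C[C@]1(O[Si](CC)(CC)CC)C=C(Cl)C(O[Si](CC)(CC)CC)/C1=C/C=C/CCCC(=O)OC
F2 | step 15 | methyl (5E,7Z)-7-{(5S)-3-chloro-2,5-dihydroxy-5-[(2Z)-oct-2-enyl]cyclopent-3-enylidene}hept-5-enoate (C9 epimers) | CCCCC/C=C\C[C@]1(O)C=C(Cl)C(O)/C1=C/C=C/CCCC(=O)OC
F3 | step 10 | ethyl (4S,6Z)-2-chloro-4-ethynyl-4-[(triethylsilyl)oxy]dodeca-2,6-dienoate (mixture at C2=C3) | CCCCC/C=C\C[C@](C#C)(O[Si](CC)(CC)CC)C=C(Cl)C(=O)OCC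
F4 | step 10 | ethyl (4S,6Z)-2-chloro-4-ethynyl-4-hydroxydodeca-2,6-dienoate (mixture at C2=C3) | CCCCC/C=C\C[C@](C#C)(O)C=C(Cl)C(=O)OCC
F5 | step 10 | (5S)-3-chloro-5-ethynyl-5-[(2Z)-oct-2-enyl]furan-2(5H)-one | CCCCC/C=C\C[C@]1(C#C)OC(=O)C(Cl)=C1
F6 | step 10 | (2E,4S,6Z)-2-chloro-4-ethynyldodeca-2,6-diene-1,4-diol | CCCCC/C=C\C[C@](C#C)(O)/C=C(Cl)\CO
F7 | step 10 | (2E,4S,6Z)-2-chloro-4-ethynyl-1,4-bis[(triethylsilyl)oxy]dodeca-2,6-diene | CCCCC/C=C\C[C@](C#C)(O[Si](CC)(CC)CC)/C=C(Cl)\CO[Si](CC)(CC)CC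
F8 | step 3 | (2R)-2-{[(4-methoxybenzyl)oxy]methyl}dec-4-yne-1,2-diol | CCCCCC#CC[C@](CO)(O)COCc1ccc(OC)cc1
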